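**Retrosynthetic overview**

- The target is cut at C8–C9: a Mizoroki–Heck vinylation, as the last step, joins an unprotected C11 vinyl triol (ring A with its three carbinol centres) to a C29 heptaenyl iodide that already carries the dihydrofuran end group.
- Enabling feature: C6 of ring A is a fully substituted carbinol carbon between the quaternary C1 and C5. Its vinyl group C7=C8 therefore has no allylic hydrogen, carbopalladation at C8 can only be followed by loss of H8, and the 7E-diene forms with all hydroxyls free.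
- The C29 iodide comes from two Wittig olefinations (C11'=C12', then C11=C12) of the C10 dialdehyde with a furanoid C15 phosphonium salt and a 3-iodobut-2-enyl phosphonium salt.
- Both end groups come from one epoxy aldehyde (Katsuki–Sharpless epoxidation sets C5 and C6). The vinyl oxirane is converted by palladium/CO2 into a carbonate with retention, which gives the cis-5,6-diol. The ethynyl oxirane is taken through Sonogashira coupling, anti-SN2' hydride delivery and gold-catalysed 5-endo cyclisation, which sets C8'.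
- Ring order: both cyclohexane rings come from (4R,6R)-actinol; the oxirane is formed in step 5; a temporary dioxolanone on ring A is formed in step 8 and removed in step 9; the dihydrofuran ring is formed in step 16.

Key step: step 24

Assumption: (4R,6R)-actinol is taken as a purchasable building block; C1–C15 and C1'–C15' are carotenoid locants (primes for the furanoid half) and TBS is tert-butyldimethylsilyl.

**Step 1**
Reactants: 1 (4R,6R)-4-hydroxy-2,2,6-trimethylcyclohexan-1-one [(4R,6R)-actinol]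
Product: 2 (4R,6R)-4-(TBS-oxy)-2,2,6-trimethylcyclohexan-1-one
Conditions: TBSCl, imidazole, DMF, rt
Reagents that add atoms: tert-butyldimethylsilyl chloride, CC(C)(C)[Si](C)(C)Cl
Why: Standard silylation of the secondary alcohol; the carbinol centre that becomes C3 and C3' is not touched.

**Step 2**
Reactants: 2 (4R,6R)-4-(TBS-oxy)-2,2,6-trimethylcyclohexan-1-one
Product: 4 (4R)-4-(TBS-oxy)-2,6,6-trimethylcyclohex-1-en-1-yl trifluoromethanesulfonate, via lithium enolate 3 (not isolated)
Conditions: LDA, THF, −78 °C; then PhNTf2, −78 °C → rt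
Reagents that add atoms: N-phenylbis(trifluoromethanesulfonimide), FC(F)(F)S(=O)(=O)N(c1ccccc1)S(=O)(=O)C(F)(F)F; lithium diisopropylamide, [Li+].CC(C)[N-]C(C)C (lithium of 3 only)
Why: Enolate O-triflation; only the methyl-bearing α-carbon can enolise because the other α-carbon is quaternary, so one regioisomer should form.

**Step 3**
Reactants: 4 (4R)-4-(TBS-oxy)-2,6,6-trimethylcyclohex-1-en-1-yl trifluoromethanesulfonate
Product: 5 methyl (4R)-4-(TBS-oxy)-2,6,6-trimethylcyclohex-1-ene-1-carboxylate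
Conditions: Pd(OAc)2 (5 mol %), PPh3, CO (1 atm), MeOH, Et3N, DMF, 60 °C
Reagents that add atoms: carbon monoxide, [C-]#[O+]; methanol, CO
Why: Palladium-catalysed alkoxycarbonylation of an enol triflate installs C7 at the ester oxidation level.

**Step 4**
Reactants: 5 methyl (4R)-4-(TBS-oxy)-2,6,6-trimethylcyclohex-1-ene-1-carboxylate
Product: 6 [(4R)-4-(TBS-oxy)-2,6,6-trimethylcyclohex-1-en-1-yl]methanol
Conditions: DIBAL-H, CH2Cl2, −78 → 0 °C; aqueous Rochelle salt
Reagents that add atoms: none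
Why: 1,2-Reduction of the hindered enoate by DIBAL-H gives the allylic alcohol needed for directed epoxidation.

**Step 5**
Reactants: 6 [(4R)-4-(TBS-oxy)-2,6,6-trimethylcyclohex-1-en-1-yl]methanol
Product: 7 [(1R,4S,6R)-4-(TBS-oxy)-2,2,6-trimethyl-7-oxabicyclo[4.1.0]heptan-1-yl]methanol (oxirane anti to the silyloxy group)
Conditions: Ti(OiPr)4 (20 mol %), D-(−)-diethyl tartrate (24 mol %), t-BuOOH, 4 Å MS, CH2Cl2, −20 °C
Reagents that add atoms: tert-butyl hydroperoxide, CC(C)(C)OO
Why: Katsuki–Sharpless asymmetric epoxidation of a tetrasubstituted allylic alcohol; the D-tartrate titanium complex delivers oxygen to the C5=C6 face anti to the 3-silyloxy group and so sets C5 (R) and the C6 oxygen together under reagent control.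

**Step 6**
Reactants: 7 [(1R,4S,6R)-4-(TBS-oxy)-2,2,6-trimethyl-7-oxabicyclo[4.1.0]heptan-1-yl]methanol
Product: 8 (1S,4S,6R)-4-(TBS-oxy)-2,2,6-trimethyl-7-oxabicyclo[4.1.0]heptane-1-carbaldehyde
Conditions: (n-Pr4N)RuO4 (5 mol %), NMO, 4 Å MS, CH2Cl2, rt
Reagents that add atoms: none
Why: Ley–Griffith oxidation under neutral conditions spares the acid-labile tetrasubstituted oxirane; the aldehyde has no α-hydrogen and cannot epimerise.

**Step 7**
Reactants: 8 (1S,4S,6R)-4-(TBS-oxy)-2,2,6-trimethyl-7-oxabicyclo[4.1.0]heptane-1-carbaldehyde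
Product: 9 (1S,4S,6R)-4-(TBS-oxy)-1-ethenyl-2,2,6-trimethyl-7-oxabicyclo[4.1.0]heptane
Conditions: Ph3PCH3Br, KOtBu, THF, 0 °C → rt
Reagents that add atoms: methyltriphenylphosphonium bromide, [Br-].C[P+](c1ccccc1)(c1ccccc1)c1ccccc1
Why: Wittig methylenation of a non-enolisable aldehyde gives the vinyl oxirane (C7=C8) without touching the stereocentres.

**Step 8**
Reactants: 9 (1S,4S,6R)-4-(TBS-oxy)-1-ethenyl-2,2,6-trimethyl-7-oxabicyclo[4.1.0]heptane
Product: 10 (3aS,6S,7aR)-6-(TBS-oxy)-3a-ethenyl-4,4,7a-trimethylhexahydro-1,3-benzodioxol-2-one (cis-fused 5,6-carbonate)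
Conditions: Pd2(dba)3·CHCl3 (3 mol %), P(OiPr)3 (18 mol %), CO2 (1–3 atm), THF, rt
Reagents that add atoms: carbon dioxide, O=C=O
Why: Palladium-catalysed CO2 insertion into a vinyl oxirane (a known cis-hydroxylation equivalent): zerovalent palladium ionises the allylic C6–O bond with inversion, the C5 alkoxide takes up CO2 and the carbonate closes on C6 anti to palladium, so C6 is formed with net retention and both oxygens end on the same face (cis-5,6-diol, 6S), while C1 and C5 carry no hydrogen that could divert the π-allyl intermediate to a diene or ketone.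

**Step 9**
Reactants: 10 (3aS,6S,7aR)-6-(TBS-oxy)-3a-ethenyl-4,4,7a-trimethylhexahydro-1,3-benzodioxol-2-one
Product: 11 (1S,2R,4S)-4-(TBS-oxy)-1-ethenyl-2,6,6-trimethylcyclohexane-1,2-diol
Conditions: NaOH, MeOH/THF/H2O, 50 °C
Reagents that add atoms: none
Why: Saponification of the cyclic carbonate frees the di-tertiary cis-diol; both C–O bonds stay intact, so no stereocentre changes.

**Step 10**
Reactants: 11 (1S,2R,4S)-4-(TBS-oxy)-1-ethenyl-2,6,6-trimethylcyclohexane-1,2-diol
Product: 12 (1S,2R,4S)-1-ethenyl-2,6,6-trimethylcyclohexane-1,2,4-triol (fragment A)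
Conditions: TBAF, THF, rt
Reagents that add atoms: none
Why: Fluoride desilylation under non-acidic conditions avoids ionisation of the tertiary allylic alcohol and gives the free vinyl triol.

**Step 11**
Reactants: 8 (1S,4S,6R)-4-(TBS-oxy)-2,2,6-trimethyl-7-oxabicyclo[4.1.0]heptane-1-carbaldehyde
Product: 13 (1R,4S,6R)-4-(TBS-oxy)-1-ethynyl-2,2,6-trimethyl-7-oxabicyclo[4.1.0]heptane
Conditions: dimethyl (1-diazo-2-oxopropyl)phosphonate, K2CO3, MeOH, 0 °C → rt
Reagents that add atoms: dimethyl (1-diazo-2-oxopropyl)phosphonate, COP(=O)(OC)C(=[N+]=[N-])C(C)=O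
Why: Seyferth–Gilbert homologation in its Ohira–Bestmann form turns the non-enolisable aldehyde into the terminal alkyne (C7'≡C8') under mild base.

**Step 12**
Reactants: 14 but-2-yn-1-ol
Product: 15 (but-2-yn-1-yloxy)(tert-butyl)dimethylsilane
Conditions: TBSCl, imidazole, DMF, rt
Reagents that add atoms: tert-butyldimethylsilyl chloride, CC(C)(C)[Si](C)(C)Cl
Why: Standard silylation of the primary alcohol masks the hydroxyl for the hydrozirconation.

**Step 13**
Reactants: 15 (but-2-yn-1-yloxy)(tert-butyl)dimethylsilane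
Product: 17 tert-butyl{[(2E)-3-iodobut-2-en-1-yl]oxy}dimethylsilane, via alkenylzirconocene chloride 16 (not isolated)
Conditions: Cp2Zr(H)Cl (1.5 equiv), THF, 50 °C; then I2, 0 °C
Reagents that add atoms: iodine, II; zirconocene chloride hydride, [H][Zr](Cl)(C1C=CC=C1)C1C=CC=C1 (zirconium of 16 only)
Why: Syn-hydrozirconation with thermodynamic placement of zirconium on the methyl-bearing alkyne carbon, then iodinolysis with retention, gives the E-iodide whose geometry becomes 9E and 9'E.

**Step 14**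
Reactants: 13 (1R,4S,6R)-4-(TBS-oxy)-1-ethynyl-2,2,6-trimethyl-7-oxabicyclo[4.1.0]heptane; 17 tert-butyl{[(2E)-3-iodobut-2-en-1-yl]oxy}dimethylsilane
Product: 18 tert-butyl{[(2E)-5-[(1R,4S,6R)-4-(TBS-oxy)-2,2,6-trimethyl-7-oxabicyclo[4.1.0]heptan-1-yl]-3-methylpent-2-en-4-yn-1-yl]oxy}dimethylsilane
Conditions: Pd(PPh3)4 (5 mol %), CuI (10 mol %), i-Pr2NH, THF, rt
Reagents that add atoms: none
Why: Sonogashira coupling of the ethynyl oxirane with the alkenyl iodide proceeds with retention of the E geometry and forms the C8'–C9' bond.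

**Step 15**
Reactants: 18 the epoxy enyne of step 14
Product: 19 (1R,5S)-5-(TBS-oxy)-2-[(3E)-5-(TBS-oxy)-3-methylpenta-1,3-dien-1-ylidene]-1,3,3-trimethylcyclohexan-1-ol with the (aS) allene axis (C9' on the side of the 5'-hydroxyl)
Conditions: (IPr)CuCl (5 mol %; IPr = 1,3-bis(2,6-diisopropylphenyl)imidazol-2-ylidene), NaOtBu (5 mol %), (EtO)2MeSiH, t-BuOH, toluene, 0 °C → rt
Reagents that add atoms: none
Why: Copper hydride SN2' reduction of a propargylic oxirane (a known route to α-hydroxyallenes): syn-hydrocupration (hydride to C8', copper to C7') followed by anti β-alkoxide elimination delivers hydride anti to the C6'–O bond, which keeps C5' (R) and sets the allene axis with C9' on the face of the 5'-hydroxyl.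

**Step 16**
Reactants: 19 the (aS)-allenyl carbinol of step 15
Product: 20 (2R,6S,7aR)-6-(TBS-oxy)-2-[(2E)-4-(TBS-oxy)but-2-en-2-yl]-4,4,7a-trimethyl-2,4,5,6,7,7a-hexahydro-1-benzofuran
Conditions: AuCl3 (5 mol %), THF, rt, dark
Reagents that add atoms: none
Why: Gold-catalysed 5-endo cycloisomerisation of an α-hydroxyallene to a 2,5-dihydrofuran with axis-to-centre chirality transfer: the 5'-oxygen can reach C8' only from its own side of the allene, which places the C9' substituent trans to the 5'-methyl and gives 8'R.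

**Step 17**
Reactants: 20 the bis-silyl dihydrofuran of step 16
Product: 21 (2E)-3-[(2R,6S,7aR)-6-hydroxy-4,4,7a-trimethyl-2,4,5,6,7,7a-hexahydro-1-benzofuran-2-yl]but-2-en-1-ol
Conditions: TBAF (2.5 equiv), THF, rt
Reagents that add atoms: none
Why: Fluoride removes both silyl ethers without acid, so the doubly allylic C8'–O bond cannot ionise and C8' is kept.

**Step 18**
Reactants: 21 the furanoid diol of step 17
Product: 22 (2R,6S,7aR)-2-[(2E)-4-bromobut-2-en-2-yl]-4,4,7a-trimethyl-2,4,5,6,7,7a-hexahydro-1-benzofuran-6-ol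
Conditions: NBS, Me2S, CH2Cl2, −20 → 0 °C
Reagents that add atoms: N-bromosuccinimide, BrN1C(=O)CCC1=O
Why: Corey–Kim halogenation is selective for the primary allylic alcohol over the saturated secondary 3'-hydroxyl and generates no strong acid.

**Step 19**
Reactants: 22 the allylic bromide of step 18
Product: 23 {(2E)-3-[(2R,6S,7aR)-6-hydroxy-4,4,7a-trimethyl-2,4,5,6,7,7a-hexahydro-1-benzofuran-2-yl]but-2-en-1-yl}triphenylphosphonium bromide
Conditions: PPh3, toluene/CH2Cl2, rt
Reagents that add atoms: triphenylphosphine, c1ccc(cc1)P(c1ccccc1)c1ccccc1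
Why: SN2 quaternisation of the primary allylic bromide under neutral conditions gives the furanoid C15 Wittig salt.

**Step 20**
Reactants: 23 the furanoid C15 phosphonium bromide; 24 (2E,4E,6E)-2,7-dimethylocta-2,4,6-trienedial
Product: 26 (2E,4E,6E,8E,10E)-11-[(2R,6S,7aR)-6-hydroxy-4,4,7a-trimethyl-2,4,5,6,7,7a-hexahydro-1-benzofuran-2-yl]-2,7-dimethyldodeca-2,4,6,8,10-pentaenal, via phosphorus ylide 25 (not isolated)
Conditions: 24 (3 equiv), NaOMe, MeOH/CH2Cl2, 0 °C → rt; then heptane, 80 °C, dark (Z → E)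
Reagents that add atoms: none
Why: Wittig olefination of the excess symmetrical dialdehyde by the semistabilised allylic ylide forms C11'=C12' on one side only, and the unhindered disubstituted Z isomer should equilibrate thermally to the all-E aldehyde.

**Step 21**
Reactants: 17 tert-butyl{[(2E)-3-iodobut-2-en-1-yl]oxy}dimethylsilane
Product: 27 (2E)-1-bromo-3-iodobut-2-ene
Conditions: Ph3PBr2, CH2Cl2, 0 °C → rt
Reagents that add atoms: dibromotriphenylphosphorane, BrP(Br)(c1ccccc1)(c1ccccc1)c1ccccc1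
Why: Direct conversion of a primary allylic silyl ether into the bromide by the phosphorane leaves the alkenyl iodide and its geometry untouched.

**Step 22**
Reactants: 27 (2E)-1-bromo-3-iodobut-2-ene
Product: 28 [(2E)-3-iodobut-2-en-1-yl]triphenylphosphonium bromide
Conditions: PPh3, toluene, rt
Reagents that add atoms: triphenylphosphine, c1ccc(cc1)P(c1ccccc1)c1ccccc1
Why: SN2 quaternisation at the allylic bromide is much faster than any reaction at the sp2 C–I bond.

**Step 23**
Reactants: 26 the C25 aldehyde of step 20; 28 [(2E)-3-iodobut-2-en-1-yl]triphenylphosphonium bromide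
Product: 30 (2R,6S,7aR)-2-[(2E,4E,6E,8E,10E,12E,14E)-15-iodo-6,11-dimethylhexadeca-2,4,6,8,10,12,14-heptaen-2-yl]-4,4,7a-trimethyl-2,4,5,6,7,7a-hexahydro-1-benzofuran-6-ol (fragment B), via iodoallyl ylide 29 (not isolated)
Conditions: NaOMe, MeOH/CH2Cl2, −20 °C → rt, dark; then EtOAc, 60 °C (Z → E)
Reagents that add atoms: none
Why: Wittig olefination with a γ-haloallyl ylide (the type used to make 1-halo-1,3-dienes) forms C11=C12 and carries the 9E alkenyl iodide into the polyene unchanged; an alkoxide base avoids halogen–metal exchange.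

**Step 24**
Reactants: 12 (1S,2R,4S)-1-ethenyl-2,6,6-trimethylcyclohexane-1,2,4-triol; 30 the C29 heptaenyl iodide of step 23
Product: 31 (3S,5R,6S,3'S,5'R,8'R)-5',8'-epoxy-5,6,5',8'-tetrahydro-β,β-carotene-3,5,6,3'-tetrol (target)
Conditions: 12 (1.5 equiv), Pd(OAc)2 (10 mol %), n-Bu4NCl, K2CO3, DMF, 40 °C, Ar, dark
Reagents that add atoms: none
Why: Oxidative addition of zerovalent palladium to the C9–I bond of 30 (with retention of 9E) gives an alkenylpalladium iodide that adds across the monosubstituted C7=C8 bond of 12, carbon to the terminus C8 and palladium to C7, and syn β-hydride elimination of H8 then forms the C8–C9-linked diene while base regenerates the catalyst. The closest known reaction type is the Mizoroki–Heck vinylation of tertiary allylic alcohols with alkenyl iodides under ligand-free phase-transfer conditions, which gives (E,E)-dienols near room temperature. No ring is closed and no stereocentre is created; the only new stereo-element is the 7E double bond, fixed by the syn-insertion and syn-elimination sequence that places C6 and C9 anti. The step needs regioselectivity for C8 and a single elimination pathway, and the substrate secures both: C6 is a fully substituted carbinol carbon flanked by the quaternary C1 and C5, so it shields C7, offers no β-hydrogen, and cannot be carried on to a carbonyl compound. The three hydroxyls of 12, the 3'-hydroxyl and the dihydrofuran of 30 are inert to the mildly basic medium, so the coupling should deliver the unprotected target directly.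

**Compound list**

1 | (4R,6R)-4-hydroxy-2,2,6-trimethylcyclohexan-1-one [(4R,6R)-actinol] | O=C1C(C)(C)C[C@H](O)C[C@H]1C | starting material
2 | (4R,6R)-4-(TBS-oxy)-2,2,6-trimethylcyclohexan-1-one | O=C1C(C)(C)C[C@H](O[Si](C)(C)C(C)(C)C)C[C@H]1C | intermediate
3 | lithium (4R)-4-(TBS-oxy)-2,6,6-trimethylcyclohex-1-en-1-olate (not isolated) | CC1=C(O[Li])C(C)(C)C[C@H](O[Si](C)(C)C(C)(C)C)C1 | intermediate
4 | (4R)-4-(TBS-oxy)-2,6,6-trimethylcyclohex-1-en-1-yl trifluoromethanesulfonate | CC1=C(OS(=O)(=O)C(F)(F)F)C(C)(C)C[C@H](O[Si](C)(C)C(C)(C)C)C1 | intermediate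
5 | methyl (4R)-4-(TBS-oxy)-2,6,6-trimethylcyclohex-1-ene-1-carboxylate | CC1=C(C(=O)OC)C(C)(C)C[C@H](O[Si](C)(C)C(C)(C)C)C1 | intermediate
6 | [(4R)-4-(TBS-oxy)-2,6,6-trimethylcyclohex-1-en-1-yl]methanol | CC1=C(CO)C(C)(C)C[C@H](O[Si](C)(C)C(C)(C)C)C1 | intermediate
7 | [(1R,4S,6R)-4-(TBS-oxy)-2,2,6-trimethyl-7-oxabicyclo[4.1.0]heptan-1-yl]methanol | OC[C@]12C(C)(C)C[C@H](O[Si](C)(C)C(C)(C)C)C[C@@]1(C)O2 | intermediate
8 | (1S,4S,6R)-4-(TBS-oxy)-2,2,6-trimethyl-7-oxabicyclo[4.1.0]heptane-1-carbaldehyde | O=C[C@]12C(C)(C)C[C@H](O[Si](C)(C)C(C)(C)C)C[C@@]1(C)O2 | intermediate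
9 | (1S,4S,6R)-4-(TBS-oxy)-1-ethenyl-2,2,6-trimethyl-7-oxabicyclo[4.1.0]heptane | C=C[C@]12C(C)(C)C[C@H](O[Si](C)(C)C(C)(C)C)C[C@@]1(C)O2 | intermediate
10 | (3aS,6S,7aR)-6-(TBS-oxy)-3a-ethenyl-4,4,7a-trimethylhexahydro-1,3-benzodioxol-2-one | C=C[C@]12C(C)(C)C[C@H](O[Si](C)(C)C(C)(C)C)C[C@@]1(C)OC(=O)O2 | intermediate
11 | (1S,2R,4S)-4-(TBS-oxy)-1-ethenyl-2,6,6-trimethylcyclohexane-1,2-diol | C=C[C@]1(O)C(C)(C)C[C@H](O[Si](C)(C)C(C)(C)C)C[C@@]1(C)O | intermediate
12 | (1S,2R,4S)-1-ethenyl-2,6,6-trimethylcyclohexane-1,2,4-triol (fragment A) | C=C[C@]1(O)C(C)(C)C[C@H](O)C[C@@]1(C)O | intermediate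
13 | (1R,4S,6R)-4-(TBS-oxy)-1-ethynyl-2,2,6-trimethyl-7-oxabicyclo[4.1.0]heptane | C#C[C@]12C(C)(C)C[C@H](O[Si](C)(C)C(C)(C)C)C[C@@]1(C)O2 | intermediate
14 | but-2-yn-1-ol | CC#CCO | starting material
15 | (but-2-yn-1-yloxy)(tert-butyl)dimethylsilane | CC#CCO[Si](C)(C)C(C)(C)C | intermediate
16 | chlorobis(cyclopentadienyl)[(2E)-4-(TBS-oxy)but-2-en-2-yl]zirconium (not isolated) | C/C(=C\CO[Si](C)(C)C(C)(C)C)[Zr](Cl)(C1C=CC=C1)C1C=CC=C1 | intermediate
17 | tert-butyl{[(2E)-3-iodobut-2-en-1-yl]oxy}dimethylsilane | C/C(I)=C\CO[Si](C)(C)C(C)(C)C | intermediate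
18 | tert-butyl{[(2E)-5-[(1R,4S,6R)-4-(TBS-oxy)-2,2,6-trimethyl-7-oxabicyclo[4.1.0]heptan-1-yl]-3-methylpent-2-en-4-yn-1-yl]oxy}dimethylsilane | C/C(C#C[C@]12C(C)(C)C[C@H](O[Si](C)(C)C(C)(C)C)C[C@@]1(C)O2)=C\CO[Si](C)(C)C(C)(C)C | intermediate
19 | (1R,5S)-5-(TBS-oxy)-2-[(3E)-5-(TBS-oxy)-3-methylpenta-1,3-dien-1-ylidene]-1,3,3-trimethylcyclohexan-1-ol, (aS) allene axis with C9' syn to the hydroxyl | C/C(=C\CO[Si](C)(C)C(C)(C)C)C([H])=[C@]=C1C(C)(C)C[C@H](O[Si](C)(C)C(C)(C)C)C[C@@]1(C)O | intermediate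
20 | (2R,6S,7aR)-6-(TBS-oxy)-2-[(2E)-4-(TBS-oxy)but-2-en-2-yl]-4,4,7a-trimethyl-2,4,5,6,7,7a-hexahydro-1-benzofuran | CC(C)(C)[Si](C)(C)OC/C=C(\C)[C@H]1C=C2C(C)(C)C[C@H](O[Si](C)(C)C(C)(C)C)C[C@@]2(C)O1 | intermediate
21 | (2E)-3-[(2R,6S,7aR)-6-hydroxy-4,4,7a-trimethyl-2,4,5,6,7,7a-hexahydro-1-benzofuran-2-yl]but-2-en-1-ol | OC/C=C(\C)[C@H]1C=C2C(C)(C)C[C@H](O)C[C@@]2(C)O1 | intermediate
22 | (2R,6S,7aR)-2-[(2E)-4-bromobut-2-en-2-yl]-4,4,7a-trimethyl-2,4,5,6,7,7a-hexahydro-1-benzofuran-6-ol | BrC/C=C(\C)[C@H]1C=C2C(C)(C)C[C@H](O)C[C@@]2(C)O1 | intermediate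
23 | {(2E)-3-[(2R,6S,7aR)-6-hydroxy-4,4,7a-trimethyl-2,4,5,6,7,7a-hexahydro-1-benzofuran-2-yl]but-2-en-1-yl}triphenylphosphonium bromide | [Br-].c1ccccc1[P+](c1ccccc1)(c1ccccc1)C/C=C(\C)[C@H]1C=C2C(C)(C)C[C@H](O)C[C@@]2(C)O1 | intermediate
24 | (2E,4E,6E)-2,7-dimethylocta-2,4,6-trienedial | O=C/C(C)=C/C=C/C=C(C)/C=O | starting material
25 | ylide of 23: {(2E)-3-[(2R,6S,7aR)-6-hydroxy-4,4,7a-trimethyl-hexahydro-1-benzofuran-2-yl]but-2-en-1-ylidene}triphenylphosphorane (not isolated) | c1ccccc1P(c1ccccc1)(c1ccccc1)=C/C=C(\C)[C@H]1C=C2C(C)(C)C[C@H](O)C[C@@]2(C)O1 | intermediate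
26 | (2E,4E,6E,8E,10E)-11-[(2R,6S,7aR)-6-hydroxy-4,4,7a-trimethyl-2,4,5,6,7,7a-hexahydro-1-benzofuran-2-yl]-2,7-dimethyldodeca-2,4,6,8,10-pentaenal | O=C/C(C)=C/C=C/C=C(C)/C=C/C=C(\C)[C@H]1C=C2C(C)(C)C[C@H](O)C[C@@]2(C)O1 | intermediate
27 | (2E)-1-bromo-3-iodobut-2-ene | C/C(I)=C\CBr | intermediate
28 | [(2E)-3-iodobut-2-en-1-yl]triphenylphosphonium bromide | [Br-].C/C(I)=C\C[P+](c1ccccc1)(c1ccccc1)c1ccccc1 | intermediate
29 | [(2E)-3-iodobut-2-en-1-ylidene]triphenylphosphorane (not isolated) | C/C(I)=C\C=P(c1ccccc1)(c1ccccc1)c1ccccc1 | intermediate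
30 | (2R,6S,7aR)-2-[(2E,4E,6E,8E,10E,12E,14E)-15-iodo-6,11-dimethylhexadeca-2,4,6,8,10,12,14-heptaen-2-yl]-4,4,7a-trimethyl-2,4,5,6,7,7a-hexahydro-1-benzofuran-6-ol (fragment B) | CC(/C=C/C=C(C)/I)=C\C=C\C=C(C)\C=C\C=C(/C)[C@H]1C=C2C(C)(C)C[C@H](O)C[C@@]2(C)O1 | intermediate
31 | (3S,5R,6S,3'S,5'R,8'R)-5',8'-epoxy-5,6,5',8'-tetrahydro-β,β-carotene-3,5,6,3'-tetrol | CC(/C=C/C=C(C)/C=C/[C@]1(O)C(C)(C)C[C@H](O)C[C@@]1(C)O)=C\C=C\C=C(C)\C=C\C=C(/C)[C@H]1C=C2C(C)(C)C[C@H](O)C[C@@]2(C)O1 | target

**Step count**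

Total: 24 steps. Longest linear sequence: 16 steps (steps 1–6, 11, 14–20, 23, 24).

**Steps most likely to fail**

Step 24. Carbopalladation beside the congested C6 may be slow, so that reduction or homocoupling of the iodide and palladium-hydride E/Z scrambling of the polyene compete. The fallback forms the same bond by Suzuki–Miyaura coupling and sets out from 12. Ozonolysis (O3, CH2Cl2/MeOH, −78 °C; Me2S) would cut the vinyl group to (1S,2R,4S)-1,2,4-trihydroxy-2,6,6-trimethylcyclohexane-1-carbaldehyde F1. Takai–Utimoto borylative olefination (CrCl2, Cl2CHB(pin), LiI, THF) would give the (E)-alkenyl pinacol boronate F2. Suzuki–Miyaura coupling of this boronate with 30 (Pd(PPh3)4, aqueous K3PO4, THF, rt, dark) comes back to the route at 31.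

Step 15. Hydrocupration may take the opposite regiochemistry (copper at C8', stabilised by the adjacent alkene) and end in plain semireduction of the enyne, or the anti course may erode and give the epimeric allene axis, which would transfer to the wrong C8' configuration. The fallback is palladium–formate hydrogenolysis of the alkynyl oxirane and sets out from 18 (Pd2(dba)3·CHCl3, PBu3, HCO2NH4, THF, rt). Anti oxidative addition gives an allenylpalladium formate, and decarboxylation with reductive elimination places hydride on C8' from the palladium face. It comes back to the route at 19 and makes no new compound (F0).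

Step 8. Ionisation of the hindered tetrasubstituted oxirane may be sluggish, or the π-allyl intermediate may exchange faces (or undergo ring contraction) before the carbonate closes, with loss of retention at C6. The fallback sets out from 7. Appel iodination (I2, PPh3, imidazole, CH2Cl2) would give the epoxy iodide F3. Zinc-mediated reductive opening (Zn, EtOH, reflux) would give the allylic alcohol with retained C5–O bond and exocyclic C6=C7 methylene, F4. Hydroxyl-directed epoxidation (VO(acac)2, t-BuOOH, benzene, rt) would deliver oxygen to C6 syn to the 5-hydroxyl and give the spiro-oxirane F5. One-carbon homologation with dimethylsulfonium methylide (Me3SI, n-BuLi, THF, −10 °C → rt) would open this at C7 and eliminate to the vinyl carbinol, coming back to the route at 11.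

**Further compounds**

F1 | step 24 | (1S,2R,4S)-1,2,4-trihydroxy-2,6,6-trimethylcyclohexane-1-carbaldehyde | O=C[C@]1(O)C(C)(C)C[C@H](O)C[C@@]1(C)O
F2 | step 24 | (1S,2R,4S)-2,6,6-trimethyl-1-[(E)-2-(4,4,5,5-tetramethyl-1,3,2-dioxaborolan-2-yl)ethenyl]cyclohexane-1,2,4-triol | CC1(C)OB(/C=C/[C@]2(O)C(C)(C)C[C@H](O)C[C@@]2(C)O)OC1(C)C
F0 | step 15 | none | none
F3 | step 8 | (1S,4S,6R)-4-(TBS-oxy)-1-(iodomethyl)-2,2,6-trimethyl-7-oxabicyclo[4.1.0]heptane | IC[C@]12C(C)(C)C[C@H](O[Si](C)(C)C(C)(C)C)C[C@@]1(C)O2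
F4 | step 8 | (1R,5S)-5-(TBS-oxy)-1,3,3-trimethyl-2-methylidenecyclohexan-1-ol | C=C1C(C)(C)C[C@H](O[Si](C)(C)C(C)(C)C)C[C@@]1(C)O
F5 | step 8 | (3R,4R,6S)-6-(TBS-oxy)-4,8,8-trimethyl-1-oxaspiro[2.5]octan-4-ol | O1C[C@@]12C(C)(C)C[C@H](O[Si](C)(C)C(C)(C)C)C[C@@]2(C)O
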